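**Retrosynthetic overview**
1. Target ⇒ (desilylation, nitrile→aldehyde) a (Z)-unsaturated nitrile carrying the triene; the triene ⇒ HWE (C16=C17, geranyl phosphonate) and Wittig (C14=C15) from a C14 aldehyde that comes from an allyl group.
2. (Z)-Nitrile ⇒ HWE on a C7 ketone; C7 ketone ⇒ oxidative excision of the carvone isopropenyl group after it has relayed its chirality.
3. C10 tertiary alcohol ⇒ CH2OH-directed epoxidation of the carvone ring alkene, then hydride opening.
4. Key step: quaternary C11 (C11–C12 bond) ⇒ Ireland–Claisen [3,3] rearrangement of a silyl ketene acetal generated by Cu-catalysed conjugate addition (which sets C6) to an allyl dienoate.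
5. Dienoate ⇒ carbonylation of the dienyl triflate of (S)-carvone; the only carbocycle is bought with carvone, so no ring is formed in the route.

Assumption: locants follow the iridal skeleton (ring C6–C11; C27 = CH2OH carbon on C11; C12–C23 side chain; C1/C2 enal; C3–C5 hydroxypropyl), TBS = t-BuMe2Si, and LiN(i-Pr)2, n-BuLi and i-Bu2AlH are used as bought solutions.

**Step 1**
Reactants: 1 (S)-(+)-carvone
Product: 3 (3S)-6-methyl-3-(prop-1-en-2-yl)cyclohexa-1,5-dien-1-yl trifluoromethanesulfonate, via lithium dienolate 2 (not isolated)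
Conditions: LiN(i-Pr)2, THF, −78 °C; PhNTf2, −78 → 0 °C
Reagents that add atoms: N-phenylbis(trifluoromethanesulfonimide), O=S(=O)(N(c1ccccc1)S(=O)(=O)C(F)(F)F)C(F)(F)F; LiN(i-Pr)2, [Li+].CC(C)[N-]C(C)C (its lithium appears only in 2)
Why: Kinetic deprotonation at the α'-CH2 (C6) gives the cross-conjugated dienolate, which is O-sulfonylated (enol triflate formation) without touching the bought C7 stereocentre.

**Step 2**
Reactants: 3 dienyl triflate; 4 carbon monoxide; 5 allyl alcohol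
Product: 6 prop-2-en-1-yl (3S)-6-methyl-3-(prop-1-en-2-yl)cyclohexa-1,5-diene-1-carboxylate
Conditions: Pd(OAc)2 (5 mol %), PPh3 (10 mol %), CO (1 atm), Et3N, DMF, 40 °C
Reagents that add atoms: carbon monoxide 4, [C-]#[O+]; allyl alcohol 5, C=CCO
Why: Oxidative addition of the triflate to zerovalent palladium formed in situ, CO insertion and alcoholysis (Pd-catalysed alkoxycarbonylation) give the allyl ester and leave C7 untouched.

**Step 3**
Reactants: 6 allyl dienoate; 7 (3-bromopropoxy)(tert-butyl)dimethylsilane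
Product: 10 (1R,5S,6R)-6-{3-[(tert-butyldimethylsilyl)oxy]propyl}-2-methyl-1-(prop-2-en-1-yl)-5-(prop-1-en-2-yl)cyclohex-2-ene-1-carboxylic acid, via silyl ketene acetal 8 (not isolated), via trimethylsilyl ester 9 (not isolated)
Conditions: 7, Mg, THF (gives TBSO(CH2)3MgBr); then 6, CuBr·SMe2 (10 mol %), Me3SiCl, HMPA, THF, −78 → −40 °C; then 60 °C; aq. NH4Cl
Reagents that add atoms: [3-(tert-butyldimethylsilyloxy)propyl]magnesium bromide (from 7 and Mg), CC(C)(C)[Si](C)(C)OCCC[Mg]Br; chlorotrimethylsilane, C[Si](C)(C)Cl (its silyl group appears only in 8 and 9)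
Why: Cu-catalysed, Me3SiCl-accelerated 1,4-addition occurs at C6 anti to the adjacent C7 isopropenyl group and gives the O-allyl O-silyl ketene acetal, which on warming undergoes Ireland–Claisen [3,3] rearrangement with the allyl terminus bonding to C11 on the face opposite the new C6 chain, so the quaternary centre forms with allyl trans and CO2H cis to that chain.

**Step 4**
Reactants: 10 acid
Product: 11 [(1R,5S,6R)-6-{3-[(tert-butyldimethylsilyl)oxy]propyl}-2-methyl-1-(prop-2-en-1-yl)-5-(prop-1-en-2-yl)cyclohex-2-en-1-yl]methanol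
Conditions: LiAlH4, THF, 0 °C → reflux
Reagents that add atoms: none
Why: Hydride reduction of the carboxylic acid gives the neopentyl primary alcohol and leaves the silyl ether and the three alkenes alone.

**Step 5**
Reactants: 11 homoallylic alcohol
Product: 12 [(1R,2S,3R,4S,6S)-3-{3-[(tert-butyldimethylsilyl)oxy]propyl}-1-methyl-2-(prop-2-en-1-yl)-4-(prop-1-en-2-yl)-7-oxabicyclo[4.1.0]heptan-2-yl]methanol
Conditions: VO(acac)2 (5 mol %), t-BuOOH, CH2Cl2, 0 °C → rt
Reagents that add atoms: tert-butyl hydroperoxide, CC(C)(C)OO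
Why: Hydroxyl-directed vanadium-catalysed epoxidation of the homoallylic alcohol delivers oxygen only to the trisubstituted C9=C10 alkene and on the face of the CH2OH group, which sets C9 and C10.

**Step 6**
Reactants: 12 epoxy alcohol
Product: 13 (1S,2S,3R,4S)-3-{3-[(tert-butyldimethylsilyl)oxy]propyl}-2-(hydroxymethyl)-1-methyl-2-(prop-2-en-1-yl)-4-(prop-1-en-2-yl)cyclohexan-1-ol
Conditions: LiAlH4, THF, 0 → 50 °C
Reagents that add atoms: none
Why: Hydride opens the trisubstituted epoxide by SN2 attack at the less substituted C9, so the C10–O bond and its configuration (OH cis to CH2OH) are kept.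

**Step 7**
Reactants: 13 diol
Product: 14 (1S,2S,3R,4S)-2-{[(tert-butyldimethylsilyl)oxy]methyl}-3-{3-[(tert-butyldimethylsilyl)oxy]propyl}-1-methyl-2-(prop-2-en-1-yl)-4-(prop-1-en-2-yl)cyclohexan-1-ol
Conditions: TBSCl, imidazole, DMF, 0 °C → rt
Reagents that add atoms: tert-butyldimethylsilyl chloride, CC(C)(C)[Si](C)(C)Cl
Why: Silylation is selective for the primary alcohol over the hindered tertiary one.

**Step 8**
Reactants: 14 bis-silyl ether
Product: 16 (1S,2S,3R,4S)-2-{[(tert-butyldimethylsilyl)oxy]methyl}-3-{3-[(tert-butyldimethylsilyl)oxy]propyl}-2-(3-hydroxypropyl)-1-methyl-4-(prop-1-en-2-yl)cyclohexan-1-ol, via alkylborane 15 (not isolated)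
Conditions: (Me2CHCHMe)2BH (from BH3·THF and 2-methylbut-2-ene), THF, 0 °C; then NaOH, H2O2, 0 °C → rt
Reagents that add atoms: disiamylborane, CC(C)C(C)BC(C)C(C)C (its boron appears only in 15); hydrogen peroxide, OO
Why: Anti-Markovnikov hydroboration–oxidation with the bulky dialkylborane takes the monosubstituted allyl alkene much faster than the hindered 1,1-disubstituted isopropenyl group.

**Step 9**
Reactants: 16 primary alcohol
Product: 19 (2S,3S,4S)-3-{[(tert-butyldimethylsilyl)oxy]methyl}-2-{3-[(tert-butyldimethylsilyl)oxy]propyl}-4-hydroxy-3-(3-hydroxypropyl)-4-methylcyclohexan-1-one, via methoxy hydroperoxide 17 (not isolated), via TEMPO alkoxyamine 18 (not isolated)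
Conditions: O3, CH2Cl2/MeOH, −78 °C; then FeSO4·7H2O, TEMPO, 0 °C → rt; then mCPBA, CH2Cl2, 0 °C
Reagents that add atoms: ozone, [O-][O+]=O and methanol, CO (their atoms appear only in 17); TEMPO, CC1(C)CCCC(C)(C)N1[O] (in 18; its oxygen becomes the ketone oxygen of 19)
Why: Ozonolysis in methanol gives the α-methoxy hydroperoxide, divalent iron reduces it to an alkoxy radical that loses methyl acetate by β-scission, TEMPO traps the C7 radical and the peracid turns the alkoxyamine into the ketone (oxodealkenylation), so C7 is deliberately erased while C6, C10 and C11 are not involved.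

**Step 10**
Reactants: 19 ketone; 20 diethyl (1-cyanoethyl)phosphonate
Product: 21 (2Z)-2-[(2R,3S,4S)-3-{[(tert-butyldimethylsilyl)oxy]methyl}-2-{3-[(tert-butyldimethylsilyl)oxy]propyl}-4-hydroxy-3-(3-hydroxypropyl)-4-methylcyclohexylidene]propanenitrile
Conditions: 20 (3 equiv), NaH (2.8 equiv), THF, 0 °C; then 19, 65 °C
Reagents that add atoms: diethyl (1-cyanoethyl)phosphonate 20, CCOP(=O)(OCC)C(C)C#N
Why: Horner–Wadsworth–Emmons olefination with the small cyanophosphonate anion (too weak a base to deprotonate the alcohols or readily epimerise C6) gives the tetrasubstituted alkene with the slim nitrile on the crowded C6 side and the methyl on the C8H2 side (Z expected as the major isomer, E removed by chromatography).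

**Step 11**
Reactants: 21 hydroxy nitrile
Product: 22 (2Z)-2-[(2R,3S,4S)-3-{[(tert-butyldimethylsilyl)oxy]methyl}-2-{3-[(tert-butyldimethylsilyl)oxy]propyl}-4-hydroxy-4-methyl-3-(3-oxopropyl)cyclohexylidene]propanenitrile
Conditions: Dess–Martin periodinane, NaHCO3, CH2Cl2, 0 °C → rt
Reagents that add atoms: none
Why: Dess–Martin oxidation converts the only primary alcohol into the aldehyde while the tertiary alcohol and the nitrile are inert.

**Step 12**
Reactants: 22 aldehyde; 23 2-(triphenylphosphoranylidene)propanal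
Product: 24 (2Z)-2-[(2R,3S,4S)-3-{[(tert-butyldimethylsilyl)oxy]methyl}-2-{3-[(tert-butyldimethylsilyl)oxy]propyl}-4-hydroxy-4-methyl-3-[(3E)-4-methyl-5-oxopent-3-en-1-yl]cyclohexylidene]propanenitrile
Conditions: 23, toluene, 90 °C
Reagents that add atoms: 2-(triphenylphosphoranylidene)propanal 23, CC(C=O)=P(c1ccccc1)(c1ccccc1)c1ccccc1
Why: The Wittig reaction of the stabilised formyl ylide is aldehyde-selective and E-selective, giving the (E)-2-methyl enal (C14=C15) even if 22 rests partly as its C10–O lactol.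

**Step 13**
Reactants: 25 geranyl bromide
Product: 26 diethyl [(2E)-3,7-dimethylocta-2,6-dien-1-yl]phosphonate
Conditions: P(OEt)3, neat, 130 °C
Reagents that add atoms: triethyl phosphite, CCOP(OCC)OCC
Why: Michaelis–Arbuzov reaction of the primary allylic bromide gives the phosphonate with the 2E alkene retained.

**Step 14**
Reactants: 24 enal; 26 diethyl geranylphosphonate
Product: 27 (2Z)-2-[(2R,3S,4S)-3-{[(tert-butyldimethylsilyl)oxy]methyl}-2-{3-[(tert-butyldimethylsilyl)oxy]propyl}-4-hydroxy-4-methyl-3-[(3E,5E,7E)-4,8,12-trimethyltrideca-3,5,7,11-tetraen-1-yl]cyclohexylidene]propanenitrile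
Conditions: 26 (2.1 equiv), n-BuLi, THF, −78 °C; then 24, −78 °C → rt
Reagents that add atoms: diethyl geranylphosphonate 26, CCOP(=O)(OCC)C/C=C(\C)CCC=C(C)C
Why: Horner–Wadsworth–Emmons olefination of the enal with the lithiated allylic phosphonate forms the C16=C17 bond E-selectively (one equivalent of anion is consumed by the tertiary OH) and completes the E,E,E-triene.

**Step 15**
Reactants: 27 nitrile
Product: 29 (2Z)-2-[(2R,3S,4S)-3-{[(tert-butyldimethylsilyl)oxy]methyl}-2-{3-[(tert-butyldimethylsilyl)oxy]propyl}-4-hydroxy-4-methyl-3-[(3E,5E,7E)-4,8,12-trimethyltrideca-3,5,7,11-tetraen-1-yl]cyclohexylidene]propanal, via aldimine 28 (not isolated)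
Conditions: i-Bu2AlH (4 equiv), toluene, −78 → 0 °C; then aq. KNaC4H4O6, wet SiO2
Reagents that add atoms: water, O
Why: i-Bu2AlH adds once to the nitrile and the resulting aldimine is hydrolysed on work-up to the enal with the Z geometry retained (nitrile-to-aldehyde reduction), the triene and silyl ethers being inert.

**Step 16**
Reactants: 29 bis-TBS ether
Product: 30 (2Z)-2-[(2R,3S,4S)-4-hydroxy-3-(hydroxymethyl)-2-(3-hydroxypropyl)-4-methyl-3-[(3E,5E,7E)-4,8,12-trimethyltrideca-3,5,7,11-tetraen-1-yl]cyclohexylidene]propanal (target)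
Conditions: HF·pyridine, pyridine, THF, 0 °C → rt
Reagents that add atoms: none
Why: Fluoride-mediated desilylation removes both primary TBS ethers under conditions that do not isomerise the enal or the triene.

**Compound list**
1 | (S)-(+)-carvone, (5S)-2-methyl-5-(prop-1-en-2-yl)cyclohex-2-en-1-one | CC1=CC[C@@H](CC1=O)C(C)=C | starting material
2 | lithium (3S)-6-methyl-3-(prop-1-en-2-yl)cyclohexa-1,5-dien-1-olate | CC1=CC[C@H](C(C)=C)C=C1[O-].[Li+] | intermediate
3 | (3S)-6-methyl-3-(prop-1-en-2-yl)cyclohexa-1,5-dien-1-yl trifluoromethanesulfonate | CC1=CC[C@H](C(C)=C)C=C1OS(=O)(=O)C(F)(F)F | intermediate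
4 | carbon monoxide | [C-]#[O+] | starting material
5 | prop-2-en-1-ol (allyl alcohol) | C=CCO | starting material
6 | prop-2-en-1-yl (3S)-6-methyl-3-(prop-1-en-2-yl)cyclohexa-1,5-diene-1-carboxylate | CC1=CC[C@H](C(C)=C)C=C1C(=O)OCC=C | intermediate
7 | (3-bromopropoxy)(tert-butyl)dimethylsilane | CC(C)(C)[Si](C)(C)OCCCBr | starting material
8 | [(5S,6R)-6-{3-[(tert-butyldimethylsilyl)oxy]propyl}-2-methyl-5-(prop-1-en-2-yl)cyclohex-2-en-1-ylidene](prop-2-en-1-yloxy)methoxy(trimethyl)silane (ketene acetal geometry undefined) | CC1=CC[C@H](C(C)=C)[C@@H](CCCO[Si](C)(C)C(C)(C)C)C1=C(O[Si](C)(C)C)OCC=C | intermediate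
9 | trimethylsilyl (1R,5S,6R)-6-{3-[(tert-butyldimethylsilyl)oxy]propyl}-2-methyl-1-(prop-2-en-1-yl)-5-(prop-1-en-2-yl)cyclohex-2-ene-1-carboxylate | CC1=CC[C@H](C(C)=C)[C@@H](CCCO[Si](C)(C)C(C)(C)C)[C@@]1(CC=C)C(=O)O[Si](C)(C)C | intermediate
10 | (1R,5S,6R)-6-{3-[(tert-butyldimethylsilyl)oxy]propyl}-2-methyl-1-(prop-2-en-1-yl)-5-(prop-1-en-2-yl)cyclohex-2-ene-1-carboxylic acid | CC1=CC[C@H](C(C)=C)[C@@H](CCCO[Si](C)(C)C(C)(C)C)[C@@]1(CC=C)C(=O)O | intermediate
11 | [(1R,5S,6R)-6-{3-[(tert-butyldimethylsilyl)oxy]propyl}-2-methyl-1-(prop-2-en-1-yl)-5-(prop-1-en-2-yl)cyclohex-2-en-1-yl]methanol | CC1=CC[C@H](C(C)=C)[C@@H](CCCO[Si](C)(C)C(C)(C)C)[C@@]1(CC=C)CO | intermediate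
12 | [(1R,2S,3R,4S,6S)-3-{3-[(tert-butyldimethylsilyl)oxy]propyl}-1-methyl-2-(prop-2-en-1-yl)-4-(prop-1-en-2-yl)-7-oxabicyclo[4.1.0]heptan-2-yl]methanol (oxirane cis to CH2OH) | C[C@]12O[C@H]1C[C@H](C(C)=C)[C@@H](CCCO[Si](C)(C)C(C)(C)C)[C@@]2(CC=C)CO | intermediate
13 | (1S,2S,3R,4S)-3-{3-[(tert-butyldimethylsilyl)oxy]propyl}-2-(hydroxymethyl)-1-methyl-2-(prop-2-en-1-yl)-4-(prop-1-en-2-yl)cyclohexan-1-ol | C[C@]1(O)CC[C@H](C(C)=C)[C@@H](CCCO[Si](C)(C)C(C)(C)C)[C@@]1(CC=C)CO | intermediate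
14 | (1S,2S,3R,4S)-2-{[(tert-butyldimethylsilyl)oxy]methyl}-3-{3-[(tert-butyldimethylsilyl)oxy]propyl}-1-methyl-2-(prop-2-en-1-yl)-4-(prop-1-en-2-yl)cyclohexan-1-ol | C[C@]1(O)CC[C@H](C(C)=C)[C@@H](CCCO[Si](C)(C)C(C)(C)C)[C@@]1(CC=C)CO[Si](C)(C)C(C)(C)C | intermediate
15 | B-alkyl bis(3-methylbutan-2-yl)borane of 14 (boron on the terminal carbon of the former allyl group) | C[C@]1(O)CC[C@H](C(C)=C)[C@@H](CCCO[Si](C)(C)C(C)(C)C)[C@@]1(CCCB(C(C)C(C)C)C(C)C(C)C)CO[Si](C)(C)C(C)(C)C | intermediate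
16 | (1S,2S,3R,4S)-2-{[(tert-butyldimethylsilyl)oxy]methyl}-3-{3-[(tert-butyldimethylsilyl)oxy]propyl}-2-(3-hydroxypropyl)-1-methyl-4-(prop-1-en-2-yl)cyclohexan-1-ol | C[C@]1(O)CC[C@H](C(C)=C)[C@@H](CCCO[Si](C)(C)C(C)(C)C)[C@@]1(CCCO)CO[Si](C)(C)C(C)(C)C | intermediate
17 | (1S,2S,3R,4S)-2-{[(tert-butyldimethylsilyl)oxy]methyl}-3-{3-[(tert-butyldimethylsilyl)oxy]propyl}-4-(1-hydroperoxy-1-methoxyethyl)-2-(3-hydroxypropyl)-1-methylcyclohexan-1-ol (side-chain centre undefined) | C[C@]1(O)CC[C@H](C(C)(OC)OO)[C@@H](CCCO[Si](C)(C)C(C)(C)C)[C@@]1(CCCO)CO[Si](C)(C)C(C)(C)C | intermediate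
18 | C7 O-(2,2,6,6-tetramethylpiperidin-1-yl) alkoxyamine of the nor-alcohol of 16 (C7 epimers) | C[C@]1(O)CCC(ON2C(C)(C)CCCC2(C)C)[C@@H](CCCO[Si](C)(C)C(C)(C)C)[C@@]1(CCCO)CO[Si](C)(C)C(C)(C)C | intermediate
19 | (2S,3S,4S)-3-{[(tert-butyldimethylsilyl)oxy]methyl}-2-{3-[(tert-butyldimethylsilyl)oxy]propyl}-4-hydroxy-3-(3-hydroxypropyl)-4-methylcyclohexan-1-one | C[C@]1(O)CCC(=O)[C@@H](CCCO[Si](C)(C)C(C)(C)C)[C@@]1(CCCO)CO[Si](C)(C)C(C)(C)C | intermediate
20 | diethyl (1-cyanoethyl)phosphonate (racemic) | CCOP(=O)(OCC)C(C)C#N | starting material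
21 | (2Z)-2-[(2R,3S,4S)-3-{[(tert-butyldimethylsilyl)oxy]methyl}-2-{3-[(tert-butyldimethylsilyl)oxy]propyl}-4-hydroxy-3-(3-hydroxypropyl)-4-methylcyclohexylidene]propanenitrile | C[C@]1(O)CC/C(=C(\C)C#N)[C@@H](CCCO[Si](C)(C)C(C)(C)C)[C@@]1(CCCO)CO[Si](C)(C)C(C)(C)C | intermediate
22 | (2Z)-2-[(2R,3S,4S)-3-{[(tert-butyldimethylsilyl)oxy]methyl}-2-{3-[(tert-butyldimethylsilyl)oxy]propyl}-4-hydroxy-4-methyl-3-(3-oxopropyl)cyclohexylidene]propanenitrile | C[C@]1(O)CC/C(=C(\C)C#N)[C@@H](CCCO[Si](C)(C)C(C)(C)C)[C@@]1(CCC=O)CO[Si](C)(C)C(C)(C)C | intermediate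
23 | 2-(triphenylphosphoranylidene)propanal | CC(C=O)=P(c1ccccc1)(c1ccccc1)c1ccccc1 | starting material
24 | (2Z)-2-[(2R,3S,4S)-3-{[(tert-butyldimethylsilyl)oxy]methyl}-2-{3-[(tert-butyldimethylsilyl)oxy]propyl}-4-hydroxy-4-methyl-3-[(3E)-4-methyl-5-oxopent-3-en-1-yl]cyclohexylidene]propanenitrile | C[C@]1(O)CC/C(=C(\C)C#N)[C@@H](CCCO[Si](C)(C)C(C)(C)C)[C@@]1(CC/C=C(\C)C=O)CO[Si](C)(C)C(C)(C)C | intermediate
25 | geranyl bromide, (2E)-1-bromo-3,7-dimethylocta-2,6-diene | CC(C)=CCC/C(C)=C/CBr | starting material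
26 | diethyl [(2E)-3,7-dimethylocta-2,6-dien-1-yl]phosphonate | CCOP(=O)(OCC)C/C=C(\C)CCC=C(C)C | intermediate
27 | (2Z)-2-[(2R,3S,4S)-3-{[(tert-butyldimethylsilyl)oxy]methyl}-2-{3-[(tert-butyldimethylsilyl)oxy]propyl}-4-hydroxy-4-methyl-3-[(3E,5E,7E)-4,8,12-trimethyltrideca-3,5,7,11-tetraen-1-yl]cyclohexylidene]propanenitrile | C[C@]1(O)CC/C(=C(\C)C#N)[C@@H](CCCO[Si](C)(C)C(C)(C)C)[C@@]1(CC/C=C(C)/C=C/C=C(C)/CCC=C(C)C)CO[Si](C)(C)C(C)(C)C | intermediate
28 | (2Z)-propan-1-imine corresponding to 27 (C≡N reduced to CH=NH) | C[C@]1(O)CC/C(=C(\C)C=N)[C@@H](CCCO[Si](C)(C)C(C)(C)C)[C@@]1(CC/C=C(C)/C=C/C=C(C)/CCC=C(C)C)CO[Si](C)(C)C(C)(C)C | intermediate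
29 | (2Z)-2-[(2R,3S,4S)-3-{[(tert-butyldimethylsilyl)oxy]methyl}-2-{3-[(tert-butyldimethylsilyl)oxy]propyl}-4-hydroxy-4-methyl-3-[(3E,5E,7E)-4,8,12-trimethyltrideca-3,5,7,11-tetraen-1-yl]cyclohexylidene]propanal | C[C@]1(O)CC/C(=C(\C)C=O)[C@@H](CCCO[Si](C)(C)C(C)(C)C)[C@@]1(CC/C=C(C)/C=C/C=C(C)/CCC=C(C)C)CO[Si](C)(C)C(C)(C)C | intermediate
30 | (2Z)-2-[(2R,3S,4S)-4-hydroxy-3-(hydroxymethyl)-2-(3-hydroxypropyl)-4-methyl-3-[(3E,5E,7E)-4,8,12-trimethyltrideca-3,5,7,11-tetraen-1-yl]cyclohexylidene]propanal, CNP0179699.2 (6R,10S,11S in iridal locants) | CC(C)=CCC/C(C)=C/C=C/C(C)=C/CC[C@@]1(CO)[C@H](CCCO)/C(=C(/C)C=O)CC[C@]1(C)O | target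

**Totals**
Total step count: 16. Longest linear sequence: 15 steps (steps 1–12 and 14–16) from (S)-carvone.

**Three steps most likely to fail, with fallbacks**

Step 3 (tandem conjugate addition/Ireland–Claisen). The organocopper species may attack the allyl ester by allylic substitution, or the hindered β-carbon may react sluggishly so that no ketene acetal forms. The fallback sets out from 3 and comes back at 8. Carbonylation of 3 in methanol (Pd(OAc)2, PPh3, CO, Et3N) gives the methyl dienoate F1. The same Cu-catalysed Grignard addition with aqueous quench gives the methyl ester F2, with C6 set anti to the isopropenyl group and C11 still bearing H. Hydrolysis (LiOH, aq. dioxane, 60 °C) gives the carboxylic acid F3, and allyl bromide/K2CO3 in DMF gives the allyl ester F4. Deprotonation with LiN(i-Pr)2 and silylation with Me3SiCl (THF, −78 °C) then forms silyl ketene acetal 8, which rearranges as in the route. The allyl ester therefore never meets the organocopper reagent, and the enolate is made in a separate operation.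

Step 9 (oxodealkenylation in the presence of a free primary alcohol). The nitroxide/peracid stage may oxidise the C14 alcohol, or the radical fragmentation may be low-yielding. The fallback sets out from 16 and comes back at 19. Ozonolysis in CH2Cl2/MeOH followed by Ac2O, Et3N and DMAP (Criegee rearrangement of the peroxyacetate, with retention at C7; the C14 hydroxyl is acetylated as well) gives the diacetate F5. Methanolysis (K2CO3, MeOH) gives the diol F6. A secondary-selective oxidation (NaOCl, AcOH, 0 °C) then gives ketone 19.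

Step 10 (HWE on a hindered, enolisable ketone; reactivity, Z/E ratio and C6 integrity). The fallback sets out from 19 and comes back at 21. Lithiated 2-(trimethylsilyl)propanenitrile (from the silyl nitrile and LiN(i-Pr)2, excess, THF, −78 °C → rt) adds irreversibly to the ketone to give the β-silyl alkoxide adduct F7. This collapses by loss of Me3SiOLi (Peterson olefination) to nitrile 21, and the Z isomer is again separated from any E isomer.

**Further compounds**
F1 | step 3 | methyl (3S)-6-methyl-3-(prop-1-en-2-yl)cyclohexa-1,5-diene-1-carboxylate | CC1=CC[C@H](C(C)=C)C=C1C(=O)OC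
F2 | step 3 | methyl (5S,6R)-6-{3-[(tert-butyldimethylsilyl)oxy]propyl}-2-methyl-5-(prop-1-en-2-yl)cyclohex-2-ene-1-carboxylate (C1 epimers) | CC1=CC[C@H](C(C)=C)[C@@H](CCCO[Si](C)(C)C(C)(C)C)C1C(=O)OC
F3 | step 3 | (5S,6R)-6-{3-[(tert-butyldimethylsilyl)oxy]propyl}-2-methyl-5-(prop-1-en-2-yl)cyclohex-2-ene-1-carboxylic acid (C1 epimers) | CC1=CC[C@H](C(C)=C)[C@@H](CCCO[Si](C)(C)C(C)(C)C)C1C(=O)O
F4 | step 3 | prop-2-en-1-yl (5S,6R)-6-{3-[(tert-butyldimethylsilyl)oxy]propyl}-2-methyl-5-(prop-1-en-2-yl)cyclohex-2-ene-1-carboxylate (C1 epimers) | CC1=CC[C@H](C(C)=C)[C@@H](CCCO[Si](C)(C)C(C)(C)C)C1C(=O)OCC=C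
F5 | step 9 | (1S,2S,3S,4S)-3-(3-acetoxypropyl)-3-{[(tert-butyldimethylsilyl)oxy]methyl}-2-{3-[(tert-butyldimethylsilyl)oxy]propyl}-4-hydroxy-4-methylcyclohexyl acetate | C[C@]1(O)CC[C@H](OC(C)=O)[C@@H](CCCO[Si](C)(C)C(C)(C)C)[C@@]1(CCCOC(C)=O)CO[Si](C)(C)C(C)(C)C
F6 | step 9 | (1S,2S,3S,4S)-2-{[(tert-butyldimethylsilyl)oxy]methyl}-3-{3-[(tert-butyldimethylsilyl)oxy]propyl}-2-(3-hydroxypropyl)-1-methylcyclohexane-1,4-diol | C[C@]1(O)CC[C@H](O)[C@@H](CCCO[Si](C)(C)C(C)(C)C)[C@@]1(CCCO)CO[Si](C)(C)C(C)(C)C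
F7 | step 10 | 2-[(2S,3S,4S)-3-{[(tert-butyldimethylsilyl)oxy]methyl}-2-{3-[(tert-butyldimethylsilyl)oxy]propyl}-1,4-dihydroxy-3-(3-hydroxypropyl)-4-methylcyclohexyl]-2-(trimethylsilyl)propanenitrile (formed as its lithium alkoxide; diastereomer mixture) | C[C@]1(O)CCC(O)(C(C)(C#N)[Si](C)(C)C)[C@@H](CCCO[Si](C)(C)C(C)(C)C)[C@@]1(CCCO)CO[Si](C)(C)C(C)(C)C
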